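**Plan** (ring A = cyclobutane, ring B = cyclohexenone, ring C = seven-membered ring)
Cuts, in order: the angelate and tiglate C–O bonds; the two ring-C carbinols back to the ring-C enone and its saturated ketone; the ring-C bond from the CMe2 carbon to the future angelate carbon; the methyl, formyl and vinyl carbons on the quaternary ring-A carbon; two opposite ring-A bonds (ketene + diene); the aldol bond of an acyclic C11 chain.
Forward: C6 dienal + C5 dienolate → C11 trienoic acid → rings A and B together by intramolecular vinylketene–diene [2+2] → cyclobutanone carbon turned into the methyl/acryloyl quaternary carbon → ring C by radical closure → ring-C oxygenation → esters, angelate last.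
Enabling feature: the CMe2 carbon of ring C is quaternary and links a CH of ring A to the angelate carbinol carbon, so it can be made as a tertiary radical (hydrogen-atom transfer to an isopropenyl group on that CH) and joined to the CH2 end of a vinyl ketone on the opposite, quaternary ring-A carbon, both arms standing on the face of ring A anti to ring B.
Stereochemistry: a catalyst-set aldol carbinol acts as a relay (it makes the two possible ring A/B systems separable diastereomers and is later oxidised to the ring-B ketone); the E alkene fixes the isopropenyl group anti to ring B; methylation anti to that group sets the quaternary carbon; the angelate carbinol comes from ligand-controlled copper borylation, the tiglate carbinol from anti-selective Evans–Tishchenko reduction.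

Key step: step 12

Assumption: the (S,S)-bisphosphoramide is taken to give the 5S aldol and the (R,R)-diphosphine the needed face in the borylation; if either sense is the reverse, the mirror-image ligand is used and nothing else changes.

**Step 1**
Reactants: 1 methacrolein; 2 (triphenylphosphoranylidene)acetaldehyde
Product: 3 (2E)-4-methylpenta-2,4-dienal
Conditions: toluene, 80 °C; product kept in solution
Reagents that add atoms: (triphenylphosphoranylidene)acetaldehyde 2, O=CC=P(c1ccccc1)(c1ccccc1)c1ccccc1
Why: Wittig olefination in which the stabilised formyl ylide condenses with the aldehyde of methacrolein and, being stabilised, gives the new disubstituted double bond E.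

**Step 2**
Reactants: 4 methyl 3-methylbut-2-enoate
Product: 5 tert-butyl{[(1Z)-1-methoxy-3-methylbuta-1,3-dien-1-yl]oxy}dimethylsilane
Conditions: LiN(i-Pr)2, THF/DMPU, −78 °C; t-BuMe2SiCl, −78 °C to rt
Reagents that add atoms: tert-butylchlorodimethylsilane, CC(C)(C)[Si](C)(C)Cl
Why: Deprotonation of a γ-methyl group of the enoate and O-silylation of the extended enolate give the silyl dienol ether used as the nucleophile of a vinylogous Mukaiyama aldol addition, its ketene acetal geometry being without consequence.

**Step 3**
Reactants: 3 (2E)-4-methylpenta-2,4-dienal; 5 silyl dienol ether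
Product: 7 methyl (2E,5S,6E)-5-hydroxy-3,8-dimethylnona-2,6,8-trienoate, via trichlorosilyl aldolate 6 (not isolated)
Conditions: SiCl4 (1.1 equiv), (S,S)-bisphosphoramide derived from 2,2'-diamino-1,1'-binaphthyl (2 mol%), i-Pr2NEt (10 mol%), CH2Cl2, −78 °C; aq. NaHCO3
Reagents that add atoms: silyl dienol ether 5, C=C(C)/C=C(/OC)O[Si](C)(C)C(C)(C)C
Why: Catalytic enantioselective vinylogous Mukaiyama aldol addition in which the chiral bisphosphoramide-bound trichlorosilyl cation activates the enal for 1,2-attack by the γ-carbon of the dienolate on one aldehyde face, which sets the 5S carbinol (the later ring-B carbonyl carbon) and leaves the conjugated ester E.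

**Step 4**
Reactants: 7 methyl (2E,5S,6E)-5-hydroxy-3,8-dimethylnona-2,6,8-trienoate
Product: 8 methyl (2E,5S,6E)-3,8-dimethyl-5-(triisopropylsilyloxy)nona-2,6,8-trienoate
Conditions: i-Pr3SiOTf, 2,6-lutidine, CH2Cl2, 0 °C
Reagents that add atoms: triisopropylsilyl trifluoromethanesulfonate, CC(C)[Si](OS(=O)(=O)C(F)(F)F)(C(C)C)C(C)C
Why: Silylation of the secondary allylic alcohol with the silyl triflate and a hindered pyridine base installs a bulky, acid-tolerant ether that is carried until step 10.

**Step 5**
Reactants: 8 silyl ether ester
Product: 9 (2E,5S,6E)-3,8-dimethyl-5-(triisopropylsilyloxy)nona-2,6,8-trienoic acid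
Conditions: LiOH, THF/MeOH/H2O, rt; 1 M HCl to pH 3
Reagents that add atoms: lithium hydroxide, [Li+].[OH-]
Why: Ester saponification by hydroxide (acyl substitution), mild enough to leave the silyl ether and the E enoate untouched.

**Step 6**
Reactants: 9 trienoic acid
Product: 12 (1R,4S,5S,7S)-2-methylidene-7-(prop-1-en-2-yl)-4-(triisopropylsilyloxy)bicyclo[3.1.1]heptan-6-one, via acid chloride 10 (not isolated), via vinylketene 11 (not isolated)
Conditions: NaH, toluene, 0 °C; (COCl)2, 0 °C to rt; then slow addition to Et3N, toluene, 110 °C, high dilution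
Reagents that add atoms: none
Why: Intramolecular ketene–alkene [2+2] cycloaddition in which the acid chloride loses HCl from its γ-methyl group to give a vinylketene whose carbonyl carbon bonds to the near diene carbon (allyl-stabilised positive charge developing at the far one), so that the bridged cyclobutanone forms with the E alkene placing the isopropenyl group anti to the three-carbon bridge, while the silyloxy centre (expected anti to the forming bond, hence on the side of the isopropenyl-bearing bridge) makes the two possible ring systems diastereomers and the needed one is secured pure by chromatography.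

**Step 7**
Reactants: 12 bicyclic cyclobutanone
Product: 14 6-carbaldehyde derived from 12 (both epimers at the formyl-bearing carbon; other centres as in 12), via methyl enol ether 13 (not isolated)
Conditions: Ph3P(CH2OMe)Cl, KN(SiMe3)2, THF, 0 °C to rt; then 1 M HCl, THF, 0 °C
Reagents that add atoms: (methoxymethyl)triphenylphosphonium chloride, COC[P+](c1ccccc1)(c1ccccc1)c1ccccc1.[Cl-]; water, O
Why: Wittig methoxymethylenation of the strained, electrophilic cyclobutanone from its open face followed by acid hydrolysis of the enol ether (one-carbon homologation) gives the aldehyde, whose configuration at the formyl-bearing carbon does not matter because that carbon is enolised next.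

**Step 8**
Reactants: 14 aldehyde (epimer mixture)
Product: 15 (1R,4S,5R,6R,7S)-6-methyl-2-methylidene-7-(prop-1-en-2-yl)-4-(triisopropylsilyloxy)bicyclo[3.1.1]heptane-6-carbaldehyde
Conditions: KOt-Bu, THF, −20 °C; MeI, −20 to 0 °C
Reagents that add atoms: iodomethane, CI
Why: α-Alkylation of the aldehyde potassium enolate with iodomethane forms the quaternary ring-A carbon, the exocyclic enolate being attacked on the face turned toward ring B because the opposite face is covered by the syn-axial isopropenyl group across the cyclobutane, so the methyl group ends syn to ring B and the formyl group on the side of the isopropenyl group.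

**Step 9**
Reactants: 15 quaternary aldehyde; 16 vinylmagnesium bromide
Product: 17 allylic alcohol (1-hydroxyprop-2-enyl group in place of the formyl group of 15; both carbinol epimers)
Conditions: CH2=CHMgBr, THF, −78 to 0 °C; aq. NH4Cl
Reagents that add atoms: vinylmagnesium bromide 16, C=C[Mg]Br
Why: Grignard 1,2-addition to the hindered but non-enolisable aldehyde gives the allylic alcohol as a mixture at the new carbinol carbon, which is of no consequence because it becomes a ketone.

**Step 10**
Reactants: 17 silyl-protected allylic alcohol
Product: 18 diol (ring-B alcohol free; other centres as in 17)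
Conditions: Bu4NF, THF, rt
Reagents that add atoms: none
Why: Fluoride-induced cleavage of the Si–O bond frees the ring-B alcohol without affecting the alkenes.

**Step 11**
Reactants: 18 diol
Product: 20 (1R,5R,6R,7S)-4,6-dimethyl-6-(prop-2-enoyl)-7-(prop-1-en-2-yl)bicyclo[3.1.1]hept-3-en-2-one, via β,γ-unsaturated diketone 19 (not isolated)
Conditions: DMP, NaHCO3, CH2Cl2, 0 °C to rt; then Et3N (0.2 equiv), rt
Reagents that add atoms: none
Why: Dess–Martin oxidation converts both secondary alcohols into ketones and the amine base then moves the exocyclic double bond of the doubly activated β,γ-unsaturated ketone into conjugation (the bridgehead cannot enolise), which erases the relay stereocentre and gives the ring-B 3-methyl enone.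

**Step 12**
Reactants: 20 isopropenyl vinyl ketone
Product: 21 tricyclic diketone (ring C closed; saturated ring-C ketone next to the quaternary carbon, gem-dimethyl carbon on the ring-A CH)
Conditions: Fe(acac)3 (0.3 equiv), PhSiH3 (2.5 equiv), EtOH/ethylene glycol 5:1, 5 mM, 40 °C
Reagents that add atoms: none
Why: Fe(acac)3 and PhSiH3 in ethanol generate a trivalent iron hydride that transfers a hydrogen atom to the CH2 terminus of the electron-rich isopropenyl group, and the nucleophilic tertiary radical adds to the unsubstituted β-carbon of the vinyl ketone; the α-keto radical is reduced by divalent iron to the enolate and protonated by ethanol. The closest known reaction type is the iron-hydride hydrogen-atom-transfer reductive coupling of unactivated alkenes with enones (a Giese-type addition), used here intramolecularly. Ring C closes in the 7-endo-trig mode, because the polarity of the acceptor rules out 6-exo attack at its α-carbon. No stereocentre is created, since the new quaternary carbon carries two methyl groups. The step needs hydrogen-atom transfer to the 1,1-disubstituted alkene rather than to either electron-poor enone, and ring closure faster than β-scission of the cyclobutylcarbinyl radical. The first follows from the preference of the metal hydride for electron-rich alkenes; the second is favoured, though not guaranteed, by the two arms standing syn on ring A and anti to ring B, which holds the radical within reach of the acceptor terminus.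

**Step 13**
Reactants: 21 tricyclic diketone
Product: 23 ring-C enone (double bond between the ketone α-carbon and the CH next to the CMe2 carbon), via trimethylsilyl enol ether 22 (not isolated)
Conditions: LiN(i-Pr)2, Me3SiCl, THF, −78 °C; then Pd(OAc)2 (1.1 equiv), MeCN, rt
Reagents that add atoms: none
Why: Saegusa–Ito dehydrogenation in which kinetic deprotonation at the CH2 next to the ring-C ketone, the only α-position that can enolise (the ring-B ketone is flanked by a bridgehead), and silylation give the silyl enol ether, which divalent palladium oxidises to the conjugated enone by β-hydride elimination.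

**Step 14**
Reactants: 23 ring-C enone
Product: 25 β-hydroxy ketone (hydroxyl on the carbon next to the CMe2 carbon), via pinacol boronate 24 (not isolated)
Conditions: B2pin2, CuCl (5 mol%), (R,R)-2,3-bis(tert-butylmethylphosphino)quinoxaline (6 mol%), NaOt-Bu (10 mol%), MeOH (2 equiv), THF, rt; then NaBO3·4H2O, THF/H2O, rt
Reagents that add atoms: sodium perborate, [Na+].[O-]B1OO1
Why: Copper-catalysed conjugate borylation followed by oxidation, in which the ligand-bound monovalent copper boryl adds to the β-carbon of the less substituted ring-C enone on the face selected by the chiral diphosphine (the two faces are nearly equivalent in the substrate) and perborate replaces boron by hydroxyl with retention, setting the future angelate carbinol.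

**Step 15**
Reactants: 25 β-hydroxy ketone
Product: 26 anti-1,3-diol monoacetate (acetate on the carbinol next to the CMe2 carbon, free hydroxyl next to the quaternary carbon)
Conditions: SmI2 (0.2 equiv), MeCHO (6 equiv), THF, −10 °C
Reagents that add atoms: acetaldehyde, CC=O
Why: Evans–Tishchenko reduction in which the samarium-bound hemiacetal formed from the β-hydroxyl group and acetaldehyde transfers hydride intramolecularly to the ring-C ketone on the face of that oxygen, which gives the anti-1,3-diol with the new carbinol (future tiglate carbon) free and the old one acetylated, and leaves the ring-B enone alone.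

**Step 16**
Reactants: 26 monoacetate; 27 tigloyl chloride
Product: 28 acetate tiglate
Conditions: DMAP (0.2 equiv), pyridine, CH2Cl2, 0 to 40 °C
Reagents that add atoms: tigloyl chloride 27, C/C=C(\C)C(=O)Cl
Why: DMAP-catalysed acylation of the free neopentyl-type alcohol with the configurationally stable E acid chloride introduces the tiglate.

**Step 17**
Reactants: 28 acetate tiglate
Product: 29 hydroxy tiglate
Conditions: K2CO3 (0.3 equiv), MeOH, 0 °C
Reagents that add atoms: none
Why: Base-catalysed transesterification with methanol cleaves the unconjugated acetate in preference to the conjugated and more hindered tiglate.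

**Step 18**
Reactants: 29 hydroxy tiglate; 30 angelic acid
Product: 32 CNP0236543.4, via angelic 2,4,6-trichlorobenzoic anhydride 31 (not isolated)
Conditions: 2,4,6-trichlorobenzoyl chloride, Et3N, toluene, rt; then 29, 80 °C
Reagents that add atoms: angelic acid 30, C/C=C(/C)C(=O)O
Why: Yamaguchi-type esterification through the mixed anhydride of angelic acid with 2,4,6-trichlorobenzoic acid, run without a nucleophilic catalyst so that the Z double bond of the angelate does not isomerise.

**Compound list**
1 | methacrolein | CC(=C)C=O | starting material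
2 | (triphenylphosphoranylidene)acetaldehyde | O=CC=P(c1ccccc1)(c1ccccc1)c1ccccc1 | starting material
3 | (2E)-4-methylpenta-2,4-dienal | CC(=C)/C=C/C=O | intermediate
4 | methyl 3-methylbut-2-enoate | COC(=O)C=C(C)C | starting material
5 | tert-butyl{[(1Z)-1-methoxy-3-methylbuta-1,3-dien-1-yl]oxy}dimethylsilane | C=C(C)/C=C(/OC)O[Si](C)(C)C(C)(C)C | intermediate
6 | methyl (2E,5S,6E)-3,8-dimethyl-5-(trichlorosilyloxy)nona-2,6,8-trienoate | COC(=O)/C=C(\C)C[C@H](O[Si](Cl)(Cl)Cl)/C=C/C(C)=C | intermediate (not isolated)
7 | methyl (2E,5S,6E)-5-hydroxy-3,8-dimethylnona-2,6,8-trienoate | COC(=O)/C=C(\C)C[C@H](O)/C=C/C(C)=C | intermediate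
8 | methyl (2E,5S,6E)-3,8-dimethyl-5-(triisopropylsilyloxy)nona-2,6,8-trienoate | COC(=O)/C=C(\C)C[C@H](O[Si](C(C)C)(C(C)C)C(C)C)/C=C/C(C)=C | intermediate
9 | (2E,5S,6E)-3,8-dimethyl-5-(triisopropylsilyloxy)nona-2,6,8-trienoic acid | OC(=O)/C=C(\C)C[C@H](O[Si](C(C)C)(C(C)C)C(C)C)/C=C/C(C)=C | intermediate
10 | (2E,5S,6E)-3,8-dimethyl-5-(triisopropylsilyloxy)nona-2,6,8-trienoyl chloride | ClC(=O)/C=C(\C)C[C@H](O[Si](C(C)C)(C(C)C)C(C)C)/C=C/C(C)=C | intermediate (not isolated)
11 | (5S,6E)-8-methyl-3-methylidene-5-(triisopropylsilyloxy)nona-1,6,8-trien-1-one (vinylketene) | O=C=CC(=C)C[C@H](O[Si](C(C)C)(C(C)C)C(C)C)/C=C/C(C)=C | intermediate (not isolated)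
12 | (1R,4S,5S,7S)-2-methylidene-7-(prop-1-en-2-yl)-4-(triisopropylsilyloxy)bicyclo[3.1.1]heptan-6-one (isopropenyl anti to the three-carbon bridge, silyloxy on the side of the isopropenyl-bearing bridge) | O=C1[C@@H]2[C@@H](O[Si](C(C)C)(C(C)C)C(C)C)CC(=C)[C@H]1[C@@H]2C(C)=C | intermediate
13 | 6-(methoxymethylidene) enol ether of 12 (E/Z mixture) | COC=C1[C@@H]2[C@@H](O[Si](C(C)C)(C(C)C)C(C)C)CC(=C)[C@H]1[C@@H]2C(C)=C | intermediate (not isolated)
14 | 6-carbaldehyde derived from 12 (both epimers at the formyl-bearing carbon) | O=CC1[C@@H]2[C@@H](O[Si](C(C)C)(C(C)C)C(C)C)CC(=C)[C@H]1[C@@H]2C(C)=C | intermediate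
15 | (1R,4S,5R,6R,7S)-6-methyl-2-methylidene-7-(prop-1-en-2-yl)-4-(triisopropylsilyloxy)bicyclo[3.1.1]heptane-6-carbaldehyde (methyl syn to ring B, formyl syn to isopropenyl) | O=C[C@@]1(C)[C@@H]2[C@@H](O[Si](C(C)C)(C(C)C)C(C)C)CC(=C)[C@H]1[C@@H]2C(C)=C | intermediate
16 | vinylmagnesium bromide | C=C[Mg]Br | starting material
17 | allylic alcohol from 15 (1-hydroxyprop-2-enyl on the quaternary carbon, carbinol epimers) | C=CC(O)[C@@]1(C)[C@@H]2[C@@H](O[Si](C(C)C)(C(C)C)C(C)C)CC(=C)[C@H]1[C@@H]2C(C)=C | intermediate
18 | diol from 17 (ring-B alcohol free) | C=CC(O)[C@@]1(C)[C@@H]2[C@@H](O)CC(=C)[C@H]1[C@@H]2C(C)=C | intermediate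
19 | (1R,5R,6R,7S)-6-methyl-4-methylidene-6-(prop-2-enoyl)-7-(prop-1-en-2-yl)bicyclo[3.1.1]heptan-2-one | C=CC(=O)[C@@]1(C)[C@@H]2C(=O)CC(=C)[C@H]1[C@@H]2C(C)=C | intermediate (not isolated)
20 | (1R,5R,6R,7S)-4,6-dimethyl-6-(prop-2-enoyl)-7-(prop-1-en-2-yl)bicyclo[3.1.1]hept-3-en-2-one | C=CC(=O)[C@@]1(C)[C@@H]2C(=O)C=C(C)[C@H]1[C@@H]2C(C)=C | intermediate
21 | tricyclic diketone (ring C closed, saturated ring-C ketone) | C1CC(=O)[C@@]2(C)[C@@H]3C(=O)C=C(C)[C@H]2[C@@H]3C1(C)C | intermediate
22 | trimethylsilyl enol ether of the ring-C ketone of 21 | C1C=C(O[Si](C)(C)C)[C@@]2(C)[C@@H]3C(=O)C=C(C)[C@H]2[C@@H]3C1(C)C | intermediate (not isolated)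
23 | tricyclic bis-enone (ring-C enone) | C1=CC(=O)[C@@]2(C)[C@@H]3C(=O)C=C(C)[C@H]2[C@@H]3C1(C)C | intermediate
24 | pinacol boronate at the ring-C carbon next to the CMe2 carbon | CC1(C)OB(OC1(C)C)[C@@H]2CC(=O)[C@@]3(C)[C@@H]4C(=O)C=C(C)[C@H]3[C@@H]4C2(C)C | intermediate (not isolated)
25 | ring-C β-hydroxy ketone | O[C@@H]1CC(=O)[C@@]2(C)[C@@H]3C(=O)C=C(C)[C@H]2[C@@H]3C1(C)C | intermediate
26 | anti-1,3-diol monoacetate | CC(=O)O[C@@H]1C[C@@H](O)[C@@]2(C)[C@@H]3C(=O)C=C(C)[C@H]2[C@@H]3C1(C)C | intermediate
27 | tigloyl chloride ((2E)-2-methylbut-2-enoyl chloride) | C/C=C(\C)C(=O)Cl | starting material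
28 | acetate tiglate | CC(=O)O[C@@H]1C[C@@H](OC(=O)/C(C)=C/C)[C@@]2(C)[C@@H]3C(=O)C=C(C)[C@H]2[C@@H]3C1(C)C | intermediate
29 | hydroxy tiglate | O[C@@H]1C[C@@H](OC(=O)/C(C)=C/C)[C@@]2(C)[C@@H]3C(=O)C=C(C)[C@H]2[C@@H]3C1(C)C | intermediate
30 | angelic acid ((2Z)-2-methylbut-2-enoic acid) | C/C=C(/C)C(=O)O | starting material
31 | angelic 2,4,6-trichlorobenzoic anhydride | C/C=C(/C)C(=O)OC(=O)c1c(Cl)cc(Cl)cc1Cl | intermediate (not isolated)
32 | CNP0236543.4 (angelate tiglate diester) | C/C=C(/C)C(=O)O[C@@H]1C[C@@H](OC(=O)/C(C)=C/C)[C@@]2(C)[C@@H]3C(=O)C=C(C)[C@H]2[C@@H]3C1(C)C | target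

**Count**
Total steps: 18. Longest linear sequence: 17 steps (step 1, then steps 3–18, from methacrolein); step 2 is a one-step side branch.

**Three steps most likely to fail**

1. Step 12 (ring-C closure). What may go wrong: β-scission of the cyclobutylcarbinyl radical, which opens ring A toward a bridgehead radical stabilised by the ring-B enone, or hydrogen-atom delivery to the radical or to the vinyl ketone before closure; either can outrun the 7-endo addition. The fallback gives the acceptor a second activating group and sets out from aldehyde 15. Roskamp homologation with methyl diazoacetate and SnCl2 gives the β-keto ester F1. Bu4NF gives the alcohol F2. Dess–Martin oxidation gives the unconjugated ring-B ketone F3, which Et3N conjugates to the ring-B enone F4. Knoevenagel methylenation with paraformaldehyde and piperidinium acetate gives the 2-methylidene β-keto ester F5, an acceptor that captures alkyl radicals much faster than a vinyl ketone. Fe(acac)3 and PhSiH3 should then close ring C to the tricyclic β-keto ester F6. Krapcho dealkoxycarbonylation (LiCl, wet DMSO, 130 °C) returns to 21.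

2. Step 6 (rings A and B). What may go wrong: weak facial bias from the silyloxy centre, which lowers the throughput of the needed diastereomer, and collapse of the dipolar intermediate at the far diene terminus to a six-membered ring instead of the cyclobutanone. The fallback replaces the ketene by a keteniminium salt carrying a second control element and sets out from acid 9. Ketene 11, made as in step 6 but at room temperature, is trapped by (2R,5R)-2,5-dimethylpyrrolidine to give the β,γ-unsaturated amide F7. Tf2O and 2,4,6-collidine in 1,2-dichloroethane convert it to the keteniminium triflate F8, which should close in the same bridged sense below 80 °C to the cyclobutaniminium triflate F9. Hydrolysis with aqueous NaHCO3 returns to 12.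

3. Step 14 (angelate carbinol). What may go wrong: slow addition of the bulky copper boryl to the neopentyl β-carbon, and poor facial discrimination on a ring-C enone whose two faces are nearly equivalent. The fallback uses a small oxygen nucleophile and recycles the wrong epimer; it sets out from 23. Weitz–Scheffer epoxidation (t-BuOOH, DBU, 0 °C) of the more reactive ring-C enone gives the epoxy ketone F10 together with its face isomer F11. SmI2 in THF/MeOH at −90 °C opens both at the C–O bond next to the ketone, giving 25 and its carbinol epimer F12, which are separated. F12 is returned to 23 by mesylation and elimination (MsCl, Et3N), and 25 rejoins the route.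

**Further compounds**
F1 | step 12 | methyl β-keto ester from Roskamp homologation of 15 | COC(=O)CC(=O)[C@@]1(C)[C@@H]2[C@@H](O[Si](C(C)C)(C(C)C)C(C)C)CC(=C)[C@H]1[C@@H]2C(C)=C
F2 | step 12 | desilylated hydroxy β-keto ester | COC(=O)CC(=O)[C@@]1(C)[C@@H]2[C@@H](O)CC(=C)[C@H]1[C@@H]2C(C)=C
F3 | step 12 | β-keto ester with unconjugated ring-B ketone (exocyclic methylene) | COC(=O)CC(=O)[C@@]1(C)[C@@H]2C(=O)CC(=C)[C@H]1[C@@H]2C(C)=C
F4 | step 12 | β-keto ester with ring-B enone | COC(=O)CC(=O)[C@@]1(C)[C@@H]2C(=O)C=C(C)[C@H]1[C@@H]2C(C)=C
F5 | step 12 | 2-methylidene β-keto ester | COC(=O)C(=C)C(=O)[C@@]1(C)[C@@H]2C(=O)C=C(C)[C@H]1[C@@H]2C(C)=C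
F6 | step 12 | tricyclic β-keto ester (ester on the ring-C carbon next to the ketone, epimers) | C1C(C(=O)OC)C(=O)[C@@]2(C)[C@@H]3C(=O)C=C(C)[C@H]2[C@@H]3C1(C)C
F7 | step 6 | (2R,5R)-2,5-dimethylpyrrolidine amide of the 3-methylidene acid | C=C(CC(=O)N1[C@H](C)CC[C@H]1C)C[C@H](O[Si](C(C)C)(C(C)C)C(C)C)/C=C/C(C)=C
F8 | step 6 | keteniminium triflate | C[C@@H]1CC[C@@H](C)[N+]1=C=CC(=C)C[C@H](O[Si](C(C)C)(C(C)C)C(C)C)/C=C/C(C)=C.[O-]S(=O)(=O)C(F)(F)F
F9 | step 6 | cyclobutaniminium triflate | C[C@@H]1CC[C@@H](C)[N+]1=C1[C@@H]2[C@@H](O[Si](C(C)C)(C(C)C)C(C)C)CC(=C)[C@H]1[C@@H]2C(C)=C.[O-]S(=O)(=O)C(F)(F)F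
F10 | step 14 | ring-C epoxy ketone, oxygen on the face needed for 25 | [C@H]14O[C@@H]4C(=O)[C@@]2(C)[C@@H]3C(=O)C=C(C)[C@H]2[C@@H]3C1(C)C
F11 | step 14 | ring-C epoxy ketone, opposite face | [C@@H]14O[C@H]4C(=O)[C@@]2(C)[C@@H]3C(=O)C=C(C)[C@H]2[C@@H]3C1(C)C
F12 | step 14 | carbinol epimer of 25 | O[C@H]1CC(=O)[C@@]2(C)[C@@H]3C(=O)C=C(C)[C@H]2[C@@H]3C1(C)C
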